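The quinone ring is cut at the two bonds that tie ring carbons C2 (bearing the nonadecyl chain) and C3 (C–H) to the carbonyl carbons C1 and C4. This leaves henicos-1-yne and the maleoyl unit C1(=O)–C6H=C5H–C4(=O); because that unit is symmetric, either orientation of the alkyne gives the same quinone. The maleoyl unit is delivered as a five-membered cobaltacycle, made by insertion of monovalent cobalt into the C(O)–C(O) bond of cyclobut-3-ene-1,2-dione. In the key step the alkyne inserts into this metallacycle and reductive elimination closes the six-membered ring, forming both acyl–alkenyl bonds in one operation.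

Key step: step 4

Remark: in the SMILES of the cobalt complexes the donor bonds from phosphorus and nitrogen to cobalt are drawn as single bonds with formal charges; diol 4 forms as a cis/trans mixture whose stereocentres vanish in the same step, and the target has no stereocentre.

Step 1
Reactants: 1 1-bromononadecane
Product: 2 henicos-1-yne
Conditions: LiC≡CH·H2NCH2CH2NH2 (1.5 equiv), DMSO/THF, 0 °C to rt
Reagents that add atoms: lithium acetylide–ethylenediamine complex, [Li+].[C-]#C.NCCN
Why: SN2 alkylation of the acetylide by an unhindered primary bromide in a dipolar aprotic medium is a standard terminal-alkyne synthesis with little competing elimination.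

Step 2
Reactants: 3 3,4-di(propan-2-yloxy)cyclobut-3-ene-1,2-dione (diisopropyl squarate)
Product: 5 cyclobut-3-ene-1,2-dione, via 3,4-di(propan-2-yloxy)cyclobut-3-ene-1,2-diol 4 (not isolated)
Conditions: LiAlH4 (1.0 equiv), Et2O, −78 to 0 °C; then 2 M aq. HCl, CH2Cl2, 0 °C to rt; product kept cold and dark
Reagents that add atoms: water, O
Why: 1,2-reduction of both carbonyls (the second is a vinylogous ester) followed by acid-mediated allylic transposition with enol-ether hydrolysis at each carbinol, a twofold Stork–Danheiser-type transposition of the kind that converts squarate 1,2-adducts into cyclobutenediones, should deliver the parent dione, and the carbinol stereocentres of 4 are lost in the process.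

Step 3
Reactants: 5 cyclobut-3-ene-1,2-dione; 6 chlorotris(triphenylphosphine)cobalt CoCl(PPh3)3
Product: 8 chloro(dimethylglyoxime)(pyridine)maleoylcobalt CoCl(C5H5N)(C4H8N2O2)[C(O)CH=CHC(O)], via chlorobis(triphenylphosphine)maleoylcobalt CoCl(PPh3)2[C(O)CH=CHC(O)] 7 (not isolated)
Conditions: benzene, rt, N2; then dimethylglyoxime (1.1 equiv), pyridine, rt; complex collected by precipitation
Reagents that add atoms: dimethylglyoxime, CC(=NO)C(C)=NO; pyridine, c1ccncc1
Why: Oxidative addition of monovalent cobalt into the strained, weak C(O)–C(O) bond of the 1,2-dione gives the five-membered maleoyl metallacycle of trivalent cobalt, and ligand substitution of both phosphines by the chelating dioxime and pyridine gives an octahedral, phosphine-free complex (known metallacycle formation from cyclobutenediones followed by ligand exchange).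

Step 4
Reactants: 8 chloro(dimethylglyoxime)(pyridine)maleoylcobalt; 2 henicos-1-yne
Product: 9 2-nonadecylcyclohexa-2,5-diene-1,4-dione (2-nonadecyl-1,4-benzoquinone)
Conditions: CoCl2·6H2O (1 equiv), MeCN/ClCH2CH2Cl, 75 °C, N2
Reagents that add atoms: none
Why: The Lewis acid CoCl2 is expected to open a coordination site on the 18-electron trivalent cobalt centre of 8, whereupon alkyne 2 coordinates and inserts into one Co–acyl bond, forming the first acyl–alkenyl C–C bond and a seven-membered cobaltacycle, and C–C reductive elimination then forms the second acyl–alkenyl bond and releases the quinone with monovalent cobalt. The closest known reaction type is the quinone synthesis by insertion of alkynes into maleoyl- and phthaloylcobalt metallacycles. The six-membered ring is closed as a formal [4+2] annulation of the four-carbon maleoyl unit with the two alkyne carbons, the closing event being reductive elimination from the seven-membered metallacycle. No stereocentre is formed. Regioselectivity is not needed, because the maleoyl unit is C2-symmetric and both orientations of the terminal alkyne lead to the same 2-substituted quinone. The step needs chemoselectivity for a single insertion over alkyne oligomerisation, which the stoichiometric, coordinatively saturated metallacycle should secure, and the phosphine-free ligand set of 8 keeps triphenylphosphine, which would add to the unsubstituted quinone positions, out of the flask.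

Compound list
1 | 1-bromononadecane | CCCCCCCCCCCCCCCCCCCBr | starting material
2 | henicos-1-yne | CCCCCCCCCCCCCCCCCCCC#C | intermediate
3 | 3,4-di(propan-2-yloxy)cyclobut-3-ene-1,2-dione (diisopropyl squarate) | CC(C)OC1=C(OC(C)C)C(=O)C1=O | starting material
4 | 3,4-di(propan-2-yloxy)cyclobut-3-ene-1,2-diol (cis/trans mixture) | CC(C)OC1=C(OC(C)C)C(O)C1O | intermediate
5 | cyclobut-3-ene-1,2-dione | O=C1C=CC1=O | intermediate
6 | chlorotris(triphenylphosphine)cobalt, CoCl(PPh3)3 | Cl[Co-3]([P+](c1ccccc1)(c1ccccc1)c1ccccc1)([P+](c1ccccc1)(c1ccccc1)c1ccccc1)[P+](c1ccccc1)(c1ccccc1)c1ccccc1 | starting material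
7 | chlorobis(triphenylphosphine)maleoylcobalt, CoCl(PPh3)2[C(O)CH=CHC(O)] (1-cobaltacyclopent-3-ene-2,5-dione) | O=C1C=CC(=O)[Co-2]1(Cl)([P+](c2ccccc2)(c2ccccc2)c2ccccc2)[P+](c2ccccc2)(c2ccccc2)c2ccccc2 | intermediate
8 | chloro(dimethylglyoxime)(pyridine)maleoylcobalt, CoCl(C5H5N)(C4H8N2O2)[C(O)CH=CHC(O)] (octahedral, N,N-chelating dioxime) | O=C1C=CC(=O)[Co-3]12(Cl)([n+]3ccccc3)[N+](O)=C(C)C(C)=[N+]2O | intermediate
9 | 2-nonadecylcyclohexa-2,5-diene-1,4-dione | CCCCCCCCCCCCCCCCCCCC1=CC(=O)C=CC1=O | target

Total step count: 4
Longest linear sequence: 3 steps (steps 2, 3 and 4); step 1 is a one-step side branch.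

Steps most likely to fail

Step 4. The alkyne may oligomerise or insert twice at cobalt, or the unhindered quinone may be consumed by conjugate addition of the liberated nitrogen ligands before it is isolated. The fallback sets out from 2 and comes back at 9, and it forms the same two ring bonds by a chromium-mediated three-component union. Cr(CO)6 would be treated with (E)-2-(trimethylsilyl)ethenyllithium (from (E)-(2-bromoethenyl)trimethylsilane and t-BuLi, Et2O, −78 °C) and the acylate methylated with Me3OBF4 to give pentacarbonyl[methoxy((E)-2-(trimethylsilyl)ethenyl)carbene]chromium F1. Heating F1 with 2 in THF at 50 °C should bring about a Dötz benzannulation, in which the alkyne CH joins the carbene carbon and the alkyl-bearing alkyne carbon joins an inserted CO. The silyl group is expected to shift from carbon to oxygen in the cyclohexadienone, giving (4-methoxy-2-nonadecylphenoxy)trimethylsilane F2. Oxidation of the crude material with (NH4)2Ce(NO3)6 in aqueous MeCN at 0 °C should then give 9.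

Step 2. The second hydride delivery may stall, or the small, electrophilic dione may hydrate and polymerise during its acidic release. The fallback sets out from 3 and comes back at 5, and it replaces carbonyl reduction by C–O to C–Cl to C–H exchange at the dione oxidation level. Single reduction of 3 with LiAlH(Ot-Bu)3 (THF, −78 to 0 °C) and treatment with conc. HCl in CH2Cl2 should give 3-(propan-2-yloxy)cyclobut-3-ene-1,2-dione F3. Hydrolysis of the vinylogous ester with aqueous HCl would give 3-hydroxycyclobut-3-ene-1,2-dione F4. Oxalyl chloride with catalytic DMF in CH2Cl2 would convert this to 3-chlorocyclobut-3-ene-1,2-dione F5. Slow addition of Bu3SnH (1.0 equiv) in the presence of catalytic Pd(PPh3)4 (THF, rt) should then replace chlorine by hydrogen, the fast reaction at the C–Cl bond being expected to outrun conjugate reduction, to give 5.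

Step 3. The monovalent cobalt may bind the unsubstituted C=C bond or trigger oligomerisation of the parent dione instead of inserting into the C–C bond, or the ligand exchange may stop short. The fallback sets out from 5 (with 2) and comes back at 9, and it needs no metal. Deprotonation of 2 with n-BuLi (THF, −78 °C) and 1,2-addition of the lithium acetylide to 5 should give racemic 4-(henicos-1-yn-1-yl)-4-hydroxycyclobut-2-en-1-one F6. Heating F6 in MeCN or toluene (80–110 °C) should bring about the Moore rearrangement: electrocyclic opening to the enynylketene, closure of the six-membered ring between the ketene carbon and the alkyl-bearing alkyne carbon, and hydrogen transfer from the hydroxyl group, giving 9. In this fallback the two ring bonds are formed in two operations instead of one.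

Further compounds
F1 | step 4 | pentacarbonyl[methoxy((E)-2-(trimethylsilyl)ethenyl)carbene]chromium | COC(/C=C/[Si](C)(C)C)=[Cr](=C=O)(=C=O)(=C=O)(=C=O)=C=O
F2 | step 4 | (4-methoxy-2-nonadecylphenoxy)trimethylsilane | CCCCCCCCCCCCCCCCCCCc1cc(OC)ccc1O[Si](C)(C)C
F3 | step 2 | 3-(propan-2-yloxy)cyclobut-3-ene-1,2-dione | CC(C)OC1=CC(=O)C1=O
F4 | step 2 | 3-hydroxycyclobut-3-ene-1,2-dione | OC1=CC(=O)C1=O
F5 | step 2 | 3-chlorocyclobut-3-ene-1,2-dione | ClC1=CC(=O)C1=O
F6 | step 3 | 4-(henicos-1-yn-1-yl)-4-hydroxycyclobut-2-en-1-one (racemic) | CCCCCCCCCCCCCCCCCCCC#CC1(O)C=CC1=O
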